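## Analysis of the target

The target (C30H22O15) is a chain of five hydroxylated benzene rings held together only by four diaryl ether oxygens; it has no stereocentre and no C–C bond between rings. The rings are lettered A to E from the 3,5-dihydroxyphenoxy end, and in rings B to E position 1 is the carbon bound to the ether oxygen of the preceding ring. Ring A is 3,5-dihydroxyphenoxy. Ring B has the ring A oxygen at B1, hydroxyls at B2 and B4 and the ether oxygen to ring C at B6. Ring C has hydroxyls at C2 and C6 and the ether oxygen to ring D at C4. Ring D repeats ring B (hydroxyls at D2 and D4, ether oxygen to ring E at D6), and ring E is 2,4,6-trihydroxyphenoxy. Eleven free phenols on electron-rich rings make the compound polar, acidic and easily oxidised by air, so it should be set free only in the last step and under neutral conditions. The difficulty lies in the ether bonds: B1, C1, D1 and E1 each have oxygen substituents on both neighbouring carbons, the kind of aryl carbon at which substitution and copper coupling work least well. Rings B and D also each need one of two equivalent flanking oxygens arylated while the other two stay as hydroxyls. The strategy rests on ring B: B1 with its aryloxy group lies between the oxygen-bearing carbons B2 and B6, as the central carbon of an aryloxymalonate lies between its two ester carbons, and B3–B4–B5 is the CH2–CO–CH2 unit of a 3-oxoglutaric ester. Ring D has the same substitution, so the ring construction can be used twice.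

## Retrosynthetic reasoning

**25 from 24.** The last operation removes the ten benzyl ethers of 24 by catalytic hydrogenolysis. No skeletal bond is cut. Benzyl is the only protecting group in the route because it leaves under neutral conditions that neither the diaryl ethers nor the air-sensitive 25 suffer from.

**24 from 22 (through 23).** The free E4 hydroxyl of 24 is traced back to the formyl group of 22. The forward reaction is a peracid oxidation that turns the E4–CHO bond into an E4–O bond through formate 23. The formyl group is wanted one step earlier, where it activates the bromide for the ether coupling.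

**22 from 21 and 12.** The D6–O–E1 bond is cut on the ring E side, giving phenol 21 and bromide 12. E1 is flanked by two benzyloxy groups, so the bromide is hindered. The para formyl group makes it electron-poor, which helps the copper-catalysed arylation, and as a small symmetrical compound 12 can be used in excess. A single bromide holding rings C, D and E was considered for the arylation of ring B and set aside. It would be electron-rich as well as hindered, it could only be used one-to-one against an advanced phenol, and its own synthesis would need the ring D chemistry in any case.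

**21 from 20.** Two of the three hydroxyls of ring D in 20 are benzylated so that a single flanking hydroxyl is left for the arylation. Either flanking hydroxyl gives the same compound, so the symmetry of ring D is broken here and not in the coupling.

**20 from 18 (through 19), 18 from 16 and 4 (through 17), 16 from 15 and 2.** Ring D is taken apart as ring B is: the two ester groups at D3 and D5 are put back (20 to 18), then the D2–D3 and D6–D5 bonds are cut. This leaves aryloxymalonate 16, in which the C4 oxygen of ring C already sits on the future D1, and keto diester 4. The crowded C4–O–D1 ether is thus made in 16 by a simple substitution of phenol 15 on bromomalonate 2, before D1 becomes an aromatic carbon.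

**15 from 13 (through 14), 13 from 9 and 12.** The C4 hydroxyl of 15 again comes from a formyl group, and the B6–O–C1 bond is cut to phenol 9 and the same bromide 12. One building block therefore supplies both ring C and ring E.

**9 from 8, 8 from 6 (through 7).** The two benzyl groups on B2 and B4 are removed to triol 8, and the ester groups at B3 and B5 are restored to give diester 6. These ester groups have no counterpart in the target; they are the price of the ring construction and leave by hydrolysis and decarboxylation.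

**6 from 3 and 4 (through 5).** This is the central disconnection. Ring B is cut at B2–B3 and B6–B5, which separates the three-carbon unit B3–B4–B5 (keto diester 4) from the unit B2–B1–B6 (aryloxymalonate 3). All three new oxygens of ring B come from carbonyl groups and the ring A oxygen is already on B1, so no C–O bond has to be made at a crowded aromatic carbon. The forward reaction must acylate both methylene carbons of 4 with the two ester groups of 3 and end in an aromatic ring.

**3 from 1 and 2.** The B1–O bond is cut to phenol 1 and bromomalonate 2. Both are purchasable, and the forward reaction is an ordinary substitution at an sp3 carbon.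

**12 from 11, 11 from 10.** Bromide 12 is the dibenzyl ether of diol 11, which comes from the purchasable dimethyl ether 10 by ether cleavage. The exchange of methyl for benzyl keeps the final deprotection a single hydrogenolysis.

## Alternatives that were turned down

**Alternative 1: four late hydroxyls by C–H borylation and oxidation.**
- Disconnection: the four hydroxyls that have no ortho neighbour (on ring A, at B4, D4 and E4) are removed, leading back to the heptamethyl deoxy pentamer A2.
- Forward step: an iridium bipyridine catalyst with a diboron reagent would borylate the four C–H bonds of A2 that have no ortho substituent, and oxidation of the C–B bonds in the same flask would give tetraphenol A1. No ring is closed.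
- For it: sterically governed borylation is predictable, exactly four such C–H bonds exist in A2, and four C–O bonds would be made in one operation. In end-game economy it is stronger than the chosen route.
- Against it: A2 still contains all four crowded ether bonds, and the key step helps with none of them. A fourfold reaction must go to completion at every site. A1 is still seven methyl ethers away from the target, which calls for a strong Lewis acid on a molecule that ends with eleven phenols.
- Comparison: the chosen strategy makes two of the crowded ethers by substitution at sp3 carbon and ends with a neutral hydrogenolysis, at the cost of more steps.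

**Alternative 2: ring E from a pyranone by Claisen recyclisation.**
- Disconnection: ring E is cut at E1–E2, leading back to pyranone A4, a 4-methoxy-2-pyranone with a ring D aryloxymethyl group at its 6-position.
- Forward step: a magnesium alkoxide in hot alcohol would open the lactone to a keto enoate. The carbon between the ketone and the aryloxy group would then attack the ester carbonyl and close ring E as resorcinol A3.
- For it: the logic is related to the chosen one, since the crowded E1–O bond is made at an sp3 carbon before the ring exists. It is stronger on one point: the para oxygen arrives as a methyl ether, already told apart from the two flanking hydroxyls, whereas ring B in the chosen route appears with three like hydroxyls and needs a controlled benzylation.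
- Against it: that advantage is spent on ring E, whose three oxygens all end as free hydroxyls. The route mixes methyl, methoxymethyl and benzyl groups, so the end needs a Lewis-acid demethylation as well as hydrogenolysis. The ring closure must compete with reactions of the more acidic methylene next to the enol ether. Only the terminal ether is solved.
- Comparison: the chosen strategy uses two purchasable partners, keeps one protecting group, and builds an interior ring by a reaction that can be repeated for ring D.

**Alternative 3: ring A by cyclobutenone and ynol ether benzannulation.**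
- Disconnection: ring A is divided into a four-carbon and a two-carbon piece, 3-ethoxycyclobutenone A6 and aryl ethynyl ether A7, whose aryl group is ring B.
- Forward step: heating A6 with A7 would open the cyclobutenone to a vinylketene. A [2+2] addition to the alkyne, electrocyclic opening, 6π closure and tautomerisation (a Danheiser benzannulation) would give phenol A5.
- For it: the conditions are neutral and thermal, the regiochemistry is fixed by the polarity of the ynol ether, and there is no base and no self-condensation. In mildness and predictability of the ring-forming step it is stronger than the chosen route.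
- Against it: the effort goes into ring A, the one ring that can be bought in protected form as 1 and whose own ether carbon is unhindered. A7 has to be made from a crowded phenol in extra steps and is a labile compound. A5 carries an ethyl ether that needs harsh cleavage next to benzyl and methoxymethyl groups.
- Comparison: the chosen strategy puts its ring synthesis on rings B and D, which cannot be bought and whose ether carbons are crowded.

Key step: step 2

Remark: compounds 1, 2, 4 and 10 are taken as purchasable; ring letters and positions are used as defined in the analysis.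

## Route

Step 1
Reactants: 1 3,5-bis(benzyloxy)phenol; 2 diethyl bromomalonate
Product: 3 diethyl 2-[3,5-bis(benzyloxy)phenoxy]malonate
Conditions: K2CO3, acetone, reflux
Reagents that add atoms: none
Why: Williamson-type O-alkylation: the phenoxide of 1 displaces bromide from the doubly activated carbon of 2 (SN2), the usual way to aryloxymalonates. The later B1–O bond is formed while B1 is still an sp3 carbon and sterically open.

Step 2
Reactants: 3 diethyl 2-[3,5-bis(benzyloxy)phenoxy]malonate; 4 diethyl 3-oxopentanedioate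
Product: 6 diethyl 5-[3,5-bis(benzyloxy)phenoxy]-2,4,6-trihydroxybenzene-1,3-dicarboxylate, via open-chain triester 5 (not isolated)
Conditions: 4, NaOEt (1.0 equiv), EtOH, rt; then 3, reflux, NaOEt (1.2 equiv) added slowly; aq HCl
Reagents that add atoms: none
Why: The sodium enolate of 4 attacks one ester carbonyl of 3 in a crossed Claisen condensation, ethoxide leaves, and the B2–B3 bond is formed to give 5 as its stabilised tricarbonyl anion. After a proton shift the second methylene of the oxoglutarate part attacks the remaining ester of the former malonate in a Dieckmann closure (6-exo-trig), which forms the B6–B5 bond and closes ring B as a 2-aryloxycyclohexane-1,3,5-trione diester. Enolisation gives the aromatic ring, and deprotonation of the acidic triphenol by ethoxide takes it out of all equilibria, so the sequence should be irreversible. The closest known reaction is the alkoxide condensation of malonic ester with acetonedicarboxylic ester to diethyl 2,4,6-trihydroxyisophthalate; here the malonate carries an aryloxy group on its central carbon, which takes no part in bond formation. No stereocentre is set, since the labile sp3 centres of 5 become trigonal ring carbons. The step needs C-acylation twice: attack by an enol oxygen on the second ester would give a 4-hydroxy-2-pyranone, and closure from the aryloxy-bearing carbon would give a ring that cannot aromatise, but both are reversible under ethoxide and only the phenoxide of 6 is a sink. It also needs 3 to act as the electrophile, which the order of addition secures: 4 is the more acidic partner and is deprotonated first, and its enolate is too weak a base to convert 3 fully into its unreactive enolate. Self-condensation of 4 is the main competitor and is held down by the slow addition of the second portion of base.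

Step 3
Reactants: 6 diethyl 5-[3,5-bis(benzyloxy)phenoxy]-2,4,6-trihydroxybenzene-1,3-dicarboxylate
Product: 8 2-[3,5-bis(benzyloxy)phenoxy]benzene-1,3,5-triol, via diacid 7 (not isolated)
Conditions: KOH, H2O/EtOH (degassed), reflux, Ar; then aq HCl, 60 °C
Reagents that add atoms: none
Why: Saponification followed by decarboxylation: 2,4,6-trihydroxybenzoic acids lose CO2 readily through their keto tautomers, as vinylogous β-keto acids do. Benzyl ethers and the diaryl ether are inert to aqueous alkali, and exclusion of air protects the electron-rich triol.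

Step 4
Reactants: 8 2-[3,5-bis(benzyloxy)phenoxy]benzene-1,3,5-triol
Product: 9 3,5-bis(benzyloxy)-2-[3,5-bis(benzyloxy)phenoxy]phenol
Conditions: BnBr (2.0 equiv), K2CO3, DMF, 0 °C to rt
Reagents that add atoms: benzyl bromide, BrCc1ccccc1
Why: Williamson etherification stopped at the dibenzyl stage: the unflanked B4 hydroxyl should react first, and benzylation of either flanking hydroxyl then gives the same compound, so two of the three possible dibenzyl ethers are 9. Mono- and tribenzyl ethers and the B2,B6 isomer are separated and the monoethers recycled; the polar aprotic medium favours O- over C-benzylation.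

Step 5
Reactants: 10 4-bromo-3,5-dimethoxybenzaldehyde
Product: 11 4-bromo-3,5-dihydroxybenzaldehyde
Conditions: BBr3, CH2Cl2, −78 °C to rt; H2O
Reagents that add atoms: none
Why: Lewis-acid cleavage of aryl methyl ethers (boron–ether complex, bromide attack on methyl). The formyl group and the aryl bromide are untouched, and the boron esters are hydrolysed on work-up.

Step 6
Reactants: 11 4-bromo-3,5-dihydroxybenzaldehyde
Product: 12 3,5-bis(benzyloxy)-4-bromobenzaldehyde
Conditions: BnBr, K2CO3, DMF, 60 °C
Reagents that add atoms: benzyl bromide, BrCc1ccccc1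
Why: Exhaustive Williamson benzylation of both phenols, with no selectivity question.

Step 7
Reactants: 9 3,5-bis(benzyloxy)-2-[3,5-bis(benzyloxy)phenoxy]phenol; 12 3,5-bis(benzyloxy)-4-bromobenzaldehyde
Product: 13 3,5-bis(benzyloxy)-4-{3,5-bis(benzyloxy)-2-[3,5-bis(benzyloxy)phenoxy]phenoxy}benzaldehyde
Conditions: CuI (cat.), picolinic acid, K3PO4, DMSO, 100 °C; 12 in excess
Reagents that add atoms: none
Why: Ullmann-type diaryl ether synthesis forming the B6–O–C1 bond. The only free hydroxyl of 9 is the nucleophile, CuI with picolinic acid is a system suited to ortho-substituted partners, and the para formyl group of 12 speeds up the C–Br activation that the two flanking benzyloxy groups slow down.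

Step 8
Reactants: 13 3,5-bis(benzyloxy)-4-{3,5-bis(benzyloxy)-2-[3,5-bis(benzyloxy)phenoxy]phenoxy}benzaldehyde
Product: 15 3,5-bis(benzyloxy)-4-{3,5-bis(benzyloxy)-2-[3,5-bis(benzyloxy)phenoxy]phenoxy}phenol, via aryl formate 14 (not isolated)
Conditions: mCPBA, CH2Cl2, 0 °C to rt; then K2CO3 (cat.), MeOH, rt
Reagents that add atoms: 3-chloroperoxybenzoic acid (mCPBA), OOC(=O)c1cccc(Cl)c1
Why: Baeyer–Villiger (Dakin-type) oxidation: in the Criegee adduct the oxygen-rich aryl group migrates, as it does in 3,4,5-trialkoxybenzaldehydes, to give formate 14, which mild methanolysis cleaves. Excess peracid is destroyed before the methanolysis so that the free phenol never meets the oxidant.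

Step 9
Reactants: 15 3,5-bis(benzyloxy)-4-{3,5-bis(benzyloxy)-2-[3,5-bis(benzyloxy)phenoxy]phenoxy}phenol; 2 diethyl bromomalonate
Product: 16 diethyl 2-(3,5-bis(benzyloxy)-4-{3,5-bis(benzyloxy)-2-[3,5-bis(benzyloxy)phenoxy]phenoxy}phenoxy)malonate
Conditions: K2CO3, acetone, reflux
Reagents that add atoms: none
Why: Williamson-type O-alkylation as in step 1, now on the unflanked C4 hydroxyl of ring C; it makes the later C4–O–D1 ether while D1 is an sp3 carbon.

Step 10
Reactants: 16 diethyl 2-(3,5-bis(benzyloxy)-4-{3,5-bis(benzyloxy)-2-[3,5-bis(benzyloxy)phenoxy]phenoxy}phenoxy)malonate; 4 diethyl 3-oxopentanedioate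
Product: 18 diethyl 5-(3,5-bis(benzyloxy)-4-{3,5-bis(benzyloxy)-2-[3,5-bis(benzyloxy)phenoxy]phenoxy}phenoxy)-2,4,6-trihydroxybenzene-1,3-dicarboxylate, via open-chain triester 17 (not isolated)
Conditions: 4, NaOEt (1.0 equiv), EtOH/THF, rt; then 16, reflux, NaOEt (1.2 equiv) added slowly; aq HCl
Reagents that add atoms: none
Why: Second use of the ring construction of step 2 (crossed Claisen condensation, then Dieckmann closure, 6-exo-trig, then aromatisation), forming the D2–D3 and D6–D5 bonds and ring D. The benzyl ethers and diaryl ethers of rings A to C are inert to ethoxide, and THF is added only for solubility.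

Step 11
Reactants: 18 diethyl 5-(3,5-bis(benzyloxy)-4-{3,5-bis(benzyloxy)-2-[3,5-bis(benzyloxy)phenoxy]phenoxy}phenoxy)-2,4,6-trihydroxybenzene-1,3-dicarboxylate
Product: 20 2-(3,5-bis(benzyloxy)-4-{3,5-bis(benzyloxy)-2-[3,5-bis(benzyloxy)phenoxy]phenoxy}phenoxy)benzene-1,3,5-triol, via diacid 19 (not isolated)
Conditions: KOH, H2O/EtOH/THF (degassed), reflux, Ar; then aq HCl, 60 °C
Reagents that add atoms: none
Why: Saponification and decarboxylation as in step 3; the acids at D3 and D5 are again 2,4,6-trihydroxybenzoic acids and lose CO2 easily.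

Step 12
Reactants: 20 2-(3,5-bis(benzyloxy)-4-{3,5-bis(benzyloxy)-2-[3,5-bis(benzyloxy)phenoxy]phenoxy}phenoxy)benzene-1,3,5-triol
Product: 21 3,5-bis(benzyloxy)-2-(3,5-bis(benzyloxy)-4-{3,5-bis(benzyloxy)-2-[3,5-bis(benzyloxy)phenoxy]phenoxy}phenoxy)phenol
Conditions: BnBr (2.0 equiv), K2CO3, DMF, 0 °C to rt
Reagents that add atoms: benzyl bromide, BrCc1ccccc1
Why: Controlled Williamson dibenzylation as in step 4: D4 and one flanking hydroxyl are etherified, and either flanking hydroxyl leads to the same compound. Under- and over-benzylated material is separated and the former recycled.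

Step 13
Reactants: 21 3,5-bis(benzyloxy)-2-(3,5-bis(benzyloxy)-4-{3,5-bis(benzyloxy)-2-[3,5-bis(benzyloxy)phenoxy]phenoxy}phenoxy)phenol; 12 3,5-bis(benzyloxy)-4-bromobenzaldehyde
Product: 22 3,5-bis(benzyloxy)-4-[3,5-bis(benzyloxy)-2-(3,5-bis(benzyloxy)-4-{3,5-bis(benzyloxy)-2-[3,5-bis(benzyloxy)phenoxy]phenoxy}phenoxy)phenoxy]benzaldehyde
Conditions: CuI (cat.), picolinic acid, K3PO4, DMSO, 100 °C; 12 in excess
Reagents that add atoms: none
Why: Ullmann-type diaryl ether synthesis as in step 7, forming the D6–O–E1 bond between the single free hydroxyl of 21 and the formyl-activated bromide.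

Step 14
Reactants: 22 3,5-bis(benzyloxy)-4-[3,5-bis(benzyloxy)-2-(3,5-bis(benzyloxy)-4-{3,5-bis(benzyloxy)-2-[3,5-bis(benzyloxy)phenoxy]phenoxy}phenoxy)phenoxy]benzaldehyde
Product: 24 3,5-bis(benzyloxy)-4-[3,5-bis(benzyloxy)-2-(3,5-bis(benzyloxy)-4-{3,5-bis(benzyloxy)-2-[3,5-bis(benzyloxy)phenoxy]phenoxy}phenoxy)phenoxy]phenol, via aryl formate 23 (not isolated)
Conditions: mCPBA, CH2Cl2, 0 °C to rt; then K2CO3 (cat.), MeOH, rt
Reagents that add atoms: 3-chloroperoxybenzoic acid (mCPBA), OOC(=O)c1cccc(Cl)c1
Why: Baeyer–Villiger oxidation with aryl migration and methanolysis of the formate as in step 8; it delivers the E4 hydroxyl, which needs no further protection.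

Step 15
Reactants: 24 3,5-bis(benzyloxy)-4-[3,5-bis(benzyloxy)-2-(3,5-bis(benzyloxy)-4-{3,5-bis(benzyloxy)-2-[3,5-bis(benzyloxy)phenoxy]phenoxy}phenoxy)phenoxy]phenol
Product: 25 2-[2-(4-{2-(3,5-dihydroxyphenoxy)-3,5-dihydroxyphenoxy}-3,5-dihydroxyphenoxy)-3,5-dihydroxyphenoxy]benzene-1,3,5-triol (target)
Conditions: H2 (1 atm), Pd/C, THF/MeOH, rt; filtration and concentration under Ar
Reagents that add atoms: none
Why: Catalytic hydrogenolysis of ten aryl benzyl ethers. Diaryl ethers and the arene rings are not reduced under these conditions, and the polyphenol is isolated without base and without contact with air.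

## Compound list

1 | 3,5-bis(benzyloxy)phenol | Oc1cc(OCc2ccccc2)cc(OCc2ccccc2)c1 | starting material
2 | diethyl bromomalonate | CCOC(=O)C(Br)C(=O)OCC | starting material
3 | diethyl 2-[3,5-bis(benzyloxy)phenoxy]malonate | CCOC(=O)C(Oc1cc(OCc2ccccc2)cc(OCc2ccccc2)c1)C(=O)OCC | intermediate
4 | diethyl 3-oxopentanedioate | CCOC(=O)CC(=O)CC(=O)OCC | starting material
5 | triethyl 1-[3,5-bis(benzyloxy)phenoxy]-2,4-dioxopentane-1,3,5-tricarboxylate (mixture of stereoisomers and enol forms) | CCOC(=O)CC(=O)C(C(=O)OCC)C(=O)C(Oc1cc(OCc2ccccc2)cc(OCc2ccccc2)c1)C(=O)OCC | intermediate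
6 | diethyl 5-[3,5-bis(benzyloxy)phenoxy]-2,4,6-trihydroxybenzene-1,3-dicarboxylate | CCOC(=O)c1c(O)c(C(=O)OCC)c(O)c(Oc2cc(OCc3ccccc3)cc(OCc3ccccc3)c2)c1O | intermediate
7 | 5-[3,5-bis(benzyloxy)phenoxy]-2,4,6-trihydroxybenzene-1,3-dicarboxylic acid | OC(=O)c1c(O)c(C(=O)O)c(O)c(Oc2cc(OCc3ccccc3)cc(OCc3ccccc3)c2)c1O | intermediate
8 | 2-[3,5-bis(benzyloxy)phenoxy]benzene-1,3,5-triol | Oc1cc(O)c(Oc2cc(OCc3ccccc3)cc(OCc3ccccc3)c2)c(O)c1 | intermediate
9 | 3,5-bis(benzyloxy)-2-[3,5-bis(benzyloxy)phenoxy]phenol | Oc1cc(OCc2ccccc2)cc(OCc2ccccc2)c1Oc1cc(OCc2ccccc2)cc(OCc2ccccc2)c1 | intermediate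
10 | 4-bromo-3,5-dimethoxybenzaldehyde | COc1cc(C=O)cc(OC)c1Br | starting material
11 | 4-bromo-3,5-dihydroxybenzaldehyde | Oc1cc(C=O)cc(O)c1Br | intermediate
12 | 3,5-bis(benzyloxy)-4-bromobenzaldehyde | O=Cc1cc(OCc2ccccc2)c(Br)c(OCc2ccccc2)c1 | intermediate
13 | 3,5-bis(benzyloxy)-4-{3,5-bis(benzyloxy)-2-[3,5-bis(benzyloxy)phenoxy]phenoxy}benzaldehyde | O=Cc1cc(OCc2ccccc2)c(Oc2cc(OCc3ccccc3)cc(OCc3ccccc3)c2Oc2cc(OCc3ccccc3)cc(OCc3ccccc3)c2)c(OCc2ccccc2)c1 | intermediate
14 | 3,5-bis(benzyloxy)-4-{3,5-bis(benzyloxy)-2-[3,5-bis(benzyloxy)phenoxy]phenoxy}phenyl formate | O=COc1cc(OCc2ccccc2)c(Oc2cc(OCc3ccccc3)cc(OCc3ccccc3)c2Oc2cc(OCc3ccccc3)cc(OCc3ccccc3)c2)c(OCc2ccccc2)c1 | intermediate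
15 | 3,5-bis(benzyloxy)-4-{3,5-bis(benzyloxy)-2-[3,5-bis(benzyloxy)phenoxy]phenoxy}phenol | Oc1cc(OCc2ccccc2)c(Oc2cc(OCc3ccccc3)cc(OCc3ccccc3)c2Oc2cc(OCc3ccccc3)cc(OCc3ccccc3)c2)c(OCc2ccccc2)c1 | intermediate
16 | diethyl 2-(3,5-bis(benzyloxy)-4-{3,5-bis(benzyloxy)-2-[3,5-bis(benzyloxy)phenoxy]phenoxy}phenoxy)malonate | CCOC(=O)C(Oc1cc(OCc2ccccc2)c(Oc2cc(OCc3ccccc3)cc(OCc3ccccc3)c2Oc2cc(OCc3ccccc3)cc(OCc3ccccc3)c2)c(OCc2ccccc2)c1)C(=O)OCC | intermediate
17 | triethyl 1-(3,5-bis(benzyloxy)-4-{3,5-bis(benzyloxy)-2-[3,5-bis(benzyloxy)phenoxy]phenoxy}phenoxy)-2,4-dioxopentane-1,3,5-tricarboxylate (mixture of stereoisomers and enol forms) | CCOC(=O)CC(=O)C(C(=O)OCC)C(=O)C(Oc1cc(OCc2ccccc2)c(Oc2cc(OCc3ccccc3)cc(OCc3ccccc3)c2Oc2cc(OCc3ccccc3)cc(OCc3ccccc3)c2)c(OCc2ccccc2)c1)C(=O)OCC | intermediate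
18 | diethyl 5-(3,5-bis(benzyloxy)-4-{3,5-bis(benzyloxy)-2-[3,5-bis(benzyloxy)phenoxy]phenoxy}phenoxy)-2,4,6-trihydroxybenzene-1,3-dicarboxylate | CCOC(=O)c1c(O)c(C(=O)OCC)c(O)c(Oc2cc(OCc3ccccc3)c(Oc3cc(OCc4ccccc4)cc(OCc4ccccc4)c3Oc3cc(OCc4ccccc4)cc(OCc4ccccc4)c3)c(OCc3ccccc3)c2)c1O | intermediate
19 | 5-(3,5-bis(benzyloxy)-4-{3,5-bis(benzyloxy)-2-[3,5-bis(benzyloxy)phenoxy]phenoxy}phenoxy)-2,4,6-trihydroxybenzene-1,3-dicarboxylic acid | OC(=O)c1c(O)c(C(=O)O)c(O)c(Oc2cc(OCc3ccccc3)c(Oc3cc(OCc4ccccc4)cc(OCc4ccccc4)c3Oc3cc(OCc4ccccc4)cc(OCc4ccccc4)c3)c(OCc3ccccc3)c2)c1O | intermediate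
20 | 2-(3,5-bis(benzyloxy)-4-{3,5-bis(benzyloxy)-2-[3,5-bis(benzyloxy)phenoxy]phenoxy}phenoxy)benzene-1,3,5-triol | Oc1cc(O)c(Oc2cc(OCc3ccccc3)c(Oc3cc(OCc4ccccc4)cc(OCc4ccccc4)c3Oc3cc(OCc4ccccc4)cc(OCc4ccccc4)c3)c(OCc3ccccc3)c2)c(O)c1 | intermediate
21 | 3,5-bis(benzyloxy)-2-(3,5-bis(benzyloxy)-4-{3,5-bis(benzyloxy)-2-[3,5-bis(benzyloxy)phenoxy]phenoxy}phenoxy)phenol | Oc1cc(OCc2ccccc2)cc(OCc2ccccc2)c1Oc1cc(OCc2ccccc2)c(Oc2cc(OCc3ccccc3)cc(OCc3ccccc3)c2Oc2cc(OCc3ccccc3)cc(OCc3ccccc3)c2)c(OCc2ccccc2)c1 | intermediate
22 | 3,5-bis(benzyloxy)-4-[3,5-bis(benzyloxy)-2-(3,5-bis(benzyloxy)-4-{3,5-bis(benzyloxy)-2-[3,5-bis(benzyloxy)phenoxy]phenoxy}phenoxy)phenoxy]benzaldehyde | O=Cc1cc(OCc2ccccc2)c(Oc2cc(OCc3ccccc3)cc(OCc3ccccc3)c2Oc2cc(OCc3ccccc3)c(Oc3cc(OCc4ccccc4)cc(OCc4ccccc4)c3Oc3cc(OCc4ccccc4)cc(OCc4ccccc4)c3)c(OCc3ccccc3)c2)c(OCc2ccccc2)c1 | intermediate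
23 | 3,5-bis(benzyloxy)-4-[3,5-bis(benzyloxy)-2-(3,5-bis(benzyloxy)-4-{3,5-bis(benzyloxy)-2-[3,5-bis(benzyloxy)phenoxy]phenoxy}phenoxy)phenoxy]phenyl formate | O=COc1cc(OCc2ccccc2)c(Oc2cc(OCc3ccccc3)cc(OCc3ccccc3)c2Oc2cc(OCc3ccccc3)c(Oc3cc(OCc4ccccc4)cc(OCc4ccccc4)c3Oc3cc(OCc4ccccc4)cc(OCc4ccccc4)c3)c(OCc3ccccc3)c2)c(OCc2ccccc2)c1 | intermediate
24 | 3,5-bis(benzyloxy)-4-[3,5-bis(benzyloxy)-2-(3,5-bis(benzyloxy)-4-{3,5-bis(benzyloxy)-2-[3,5-bis(benzyloxy)phenoxy]phenoxy}phenoxy)phenoxy]phenol | Oc1cc(OCc2ccccc2)c(Oc2cc(OCc3ccccc3)cc(OCc3ccccc3)c2Oc2cc(OCc3ccccc3)c(Oc3cc(OCc4ccccc4)cc(OCc4ccccc4)c3Oc3cc(OCc4ccccc4)cc(OCc4ccccc4)c3)c(OCc3ccccc3)c2)c(OCc2ccccc2)c1 | intermediate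
25 | 2-[2-(4-{2-(3,5-dihydroxyphenoxy)-3,5-dihydroxyphenoxy}-3,5-dihydroxyphenoxy)-3,5-dihydroxyphenoxy]benzene-1,3,5-triol | Oc1cc(O)cc(Oc2c(O)cc(O)cc2Oc2c(O)cc(Oc3c(O)cc(O)cc3Oc3c(O)cc(O)cc3O)cc2O)c1 | target

## Step count and least certain steps

Total: 15 steps. Longest linear sequence: 13 steps (steps 1 to 4 and 7 to 15); steps 5 and 6 prepare bromide 12 on the side. Steps 10 and 12 to 14 repeat steps 2, 4, 7 and 8 on larger substrates and share their risks; they are not discussed separately.

**Step 2 (key step).** The most likely failure is self-condensation of 4 outrunning the crossed Claisen condensation. The ester carbonyls of 3 sit next to a carbon that carries an aryloxy group, and they are switched off whenever 3 is present as its enolate, so the intermolecular acylation may be slow and the sequence may stall before ring closure. The fallback sets out from 3 and makes the intermolecular bond with an activated acyl donor. One ester of 3 is saponified with one equivalent of KOH to 2-[3,5-bis(benzyloxy)phenoxy]-3-ethoxy-3-oxopropanoic acid F1. (COCl)2 converts it into ethyl 2-[3,5-bis(benzyloxy)phenoxy]-3-chloro-3-oxopropanoate F2. F2 acylates the magnesium enolate of 4 (MgCl2, Et3N, MeCN) at carbon to give 5, which is now isolated. NaOEt in EtOH then only has to bring about the intramolecular closure of 5, and the route is rejoined at 6. The same two ring bonds are formed, but self-condensation of 4 cannot compete under soft enolisation.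

**Step 4.** The likely failure is poor control of the degree and site of benzylation: reaction at both flanking hydroxyls, over-benzylation to the triether, or C-benzylation of the very electron-rich ring. Nothing but a modest steric preference steers the reagent. The fallback sets out from 8 and moves the symmetry-breaking event into the arylation. One equivalent of benzyl bromide with K2CO3 is used to etherify the unflanked hydroxyl, giving 5-(benzyloxy)-2-[3,5-bis(benzyloxy)phenoxy]benzene-1,3-diol F3. F3 is then arylated with a deficit of 12 under the conditions of step 7. A second arylation next to the first is held back by crowding around B1, so the product should be 3,5-bis(benzyloxy)-4-{5-(benzyloxy)-2-[3,5-bis(benzyloxy)phenoxy]-3-hydroxyphenoxy}benzaldehyde F4. Benzylation of its remaining hydroxyl leads to 13, where the route is rejoined.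

**Step 7.** The likely failure is a slow coupling that lets reduction of the C–Br bond of 12 and decomposition of the aldehyde take over, because the new ether carries three ortho substituents in all. The fallback sets out from 9 and replaces the arylation by a further turn of the ring construction:
- Alkylation of 9 with 2 (K2CO3, acetone) gives diethyl 2-{3,5-bis(benzyloxy)-2-[3,5-bis(benzyloxy)phenoxy]phenoxy}malonate F5.
- Condensation with 4 as in step 2 gives diethyl 5-{3,5-bis(benzyloxy)-2-[3,5-bis(benzyloxy)phenoxy]phenoxy}-2,4,6-trihydroxybenzene-1,3-dicarboxylate F6.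
- Hydrolysis and decarboxylation as in step 3 give 2-{3,5-bis(benzyloxy)-2-[3,5-bis(benzyloxy)phenoxy]phenoxy}benzene-1,3,5-triol F7.
- The bulky chloride TBDPSCl with imidazole silylates the unflanked hydroxyl to 2-{3,5-bis(benzyloxy)-2-[3,5-bis(benzyloxy)phenoxy]phenoxy}-5-[(tert-butyldiphenylsilyl)oxy]benzene-1,3-diol F8.
- Benzylation of both flanking hydroxyls (benzyl bromide, K2CO3, acetone) gives (3,5-bis(benzyloxy)-4-{3,5-bis(benzyloxy)-2-[3,5-bis(benzyloxy)phenoxy]phenoxy}phenoxy)(tert-butyl)diphenylsilane F9.
- Bu4NF removes the silyl group and the route is rejoined at 15, so that steps 7 and 8 are both bypassed.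

**Step 8.** The likely failure is hydride migration in the Criegee adduct, which gives the benzoic acid and not the formate. The para aryloxy donor is twisted out of conjugation by its two benzyloxy neighbours, and slow reaction would also give the peracid time to attack ring A. The fallback sets out from 13 and removes the migrating hydrogen. MeMgBr adds to the aldehyde to give racemic 1-(3,5-bis(benzyloxy)-4-{3,5-bis(benzyloxy)-2-[3,5-bis(benzyloxy)phenoxy]phenoxy}phenyl)ethan-1-ol F10. MnO2 oxidises this benzylic alcohol to 1-(3,5-bis(benzyloxy)-4-{3,5-bis(benzyloxy)-2-[3,5-bis(benzyloxy)phenoxy]phenoxy}phenyl)ethan-1-one F11. In the Baeyer–Villiger oxidation of F11 with mCPBA the aryl group migrates in preference to methyl, giving 3,5-bis(benzyloxy)-4-{3,5-bis(benzyloxy)-2-[3,5-bis(benzyloxy)phenoxy]phenoxy}phenyl acetate F12. K2CO3 in MeOH cleaves the acetate and the route is rejoined at 15.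

## Further compounds

F1 | step 2 | 2-[3,5-bis(benzyloxy)phenoxy]-3-ethoxy-3-oxopropanoic acid | CCOC(=O)C(Oc1cc(OCc2ccccc2)cc(OCc2ccccc2)c1)C(=O)O
F2 | step 2 | ethyl 2-[3,5-bis(benzyloxy)phenoxy]-3-chloro-3-oxopropanoate | CCOC(=O)C(Oc1cc(OCc2ccccc2)cc(OCc2ccccc2)c1)C(Cl)=O
F3 | step 4 | 5-(benzyloxy)-2-[3,5-bis(benzyloxy)phenoxy]benzene-1,3-diol | Oc1cc(OCc2ccccc2)cc(O)c1Oc1cc(OCc2ccccc2)cc(OCc2ccccc2)c1
F4 | step 4 | 3,5-bis(benzyloxy)-4-{5-(benzyloxy)-2-[3,5-bis(benzyloxy)phenoxy]-3-hydroxyphenoxy}benzaldehyde | O=Cc1cc(OCc2ccccc2)c(Oc2cc(OCc3ccccc3)cc(O)c2Oc2cc(OCc3ccccc3)cc(OCc3ccccc3)c2)c(OCc2ccccc2)c1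
F5 | step 7 | diethyl 2-{3,5-bis(benzyloxy)-2-[3,5-bis(benzyloxy)phenoxy]phenoxy}malonate | CCOC(=O)C(Oc1cc(OCc2ccccc2)cc(OCc2ccccc2)c1Oc1cc(OCc2ccccc2)cc(OCc2ccccc2)c1)C(=O)OCC
F6 | step 7 | diethyl 5-{3,5-bis(benzyloxy)-2-[3,5-bis(benzyloxy)phenoxy]phenoxy}-2,4,6-trihydroxybenzene-1,3-dicarboxylate | CCOC(=O)c1c(O)c(C(=O)OCC)c(O)c(Oc2cc(OCc3ccccc3)cc(OCc3ccccc3)c2Oc2cc(OCc3ccccc3)cc(OCc3ccccc3)c2)c1O
F7 | step 7 | 2-{3,5-bis(benzyloxy)-2-[3,5-bis(benzyloxy)phenoxy]phenoxy}benzene-1,3,5-triol | Oc1cc(O)c(Oc2cc(OCc3ccccc3)cc(OCc3ccccc3)c2Oc2cc(OCc3ccccc3)cc(OCc3ccccc3)c2)c(O)c1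
F8 | step 7 | 2-{3,5-bis(benzyloxy)-2-[3,5-bis(benzyloxy)phenoxy]phenoxy}-5-[(tert-butyldiphenylsilyl)oxy]benzene-1,3-diol | CC(C)(C)[Si](Oc1cc(O)c(Oc2cc(OCc3ccccc3)cc(OCc3ccccc3)c2Oc2cc(OCc3ccccc3)cc(OCc3ccccc3)c2)c(O)c1)(c1ccccc1)c1ccccc1
F9 | step 7 | (3,5-bis(benzyloxy)-4-{3,5-bis(benzyloxy)-2-[3,5-bis(benzyloxy)phenoxy]phenoxy}phenoxy)(tert-butyl)diphenylsilane | CC(C)(C)[Si](Oc1cc(OCc2ccccc2)c(Oc2cc(OCc3ccccc3)cc(OCc3ccccc3)c2Oc2cc(OCc3ccccc3)cc(OCc3ccccc3)c2)c(OCc2ccccc2)c1)(c1ccccc1)c1ccccc1
F10 | step 8 | 1-(3,5-bis(benzyloxy)-4-{3,5-bis(benzyloxy)-2-[3,5-bis(benzyloxy)phenoxy]phenoxy}phenyl)ethan-1-ol (racemic) | CC(O)c1cc(OCc2ccccc2)c(Oc2cc(OCc3ccccc3)cc(OCc3ccccc3)c2Oc2cc(OCc3ccccc3)cc(OCc3ccccc3)c2)c(OCc2ccccc2)c1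
F11 | step 8 | 1-(3,5-bis(benzyloxy)-4-{3,5-bis(benzyloxy)-2-[3,5-bis(benzyloxy)phenoxy]phenoxy}phenyl)ethan-1-one | CC(=O)c1cc(OCc2ccccc2)c(Oc2cc(OCc3ccccc3)cc(OCc3ccccc3)c2Oc2cc(OCc3ccccc3)cc(OCc3ccccc3)c2)c(OCc2ccccc2)c1
F12 | step 8 | 3,5-bis(benzyloxy)-4-{3,5-bis(benzyloxy)-2-[3,5-bis(benzyloxy)phenoxy]phenoxy}phenyl acetate | CC(=O)Oc1cc(OCc2ccccc2)c(Oc2cc(OCc3ccccc3)cc(OCc3ccccc3)c2Oc2cc(OCc3ccccc3)cc(OCc3ccccc3)c2)c(OCc2ccccc2)c1
A1 | alternative 1 | heptamethyl ether of the target with free hydroxyls on ring A and at B4, D4 and E4 | COc1cc(O)cc(Oc2c(OC)cc(O)cc2Oc2c(OC)cc(Oc3c(OC)cc(O)cc3Oc3c(OC)cc(O)cc3OC)cc2OC)c1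
A2 | alternative 1 | heptamethyl deoxy pentamer (A1 without its four hydroxyls) | COc1cccc(Oc2c(OC)cccc2Oc2c(OC)cc(Oc3c(OC)cccc3Oc3c(OC)cccc3OC)cc2OC)c1
A3 | alternative 2 | 2-[3,5-bis(benzyloxy)-2-(methoxymethoxy)phenoxy]-5-methoxybenzene-1,3-diol | COc1cc(O)c(Oc2cc(OCc3ccccc3)cc(OCc3ccccc3)c2OCOC)c(O)c1
A4 | alternative 2 | 6-{[3,5-bis(benzyloxy)-2-(methoxymethoxy)phenoxy]methyl}-4-methoxy-2H-pyran-2-one | COc1cc(COc2cc(OCc3ccccc3)cc(OCc3ccccc3)c2OCOC)oc(=O)c1
A5 | alternative 3 | 3-[2,4-bis(benzyloxy)-6-(methoxymethoxy)phenoxy]-5-ethoxyphenol | CCOc1cc(O)cc(Oc2c(OCc3ccccc3)cc(OCc3ccccc3)cc2OCOC)c1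
A6 | alternative 3 | 3-ethoxycyclobut-2-en-1-one | CCOC1=CC(=O)C1
A7 | alternative 3 | 1,5-bis(benzyloxy)-2-(ethynyloxy)-3-(methoxymethoxy)benzene | C#COc1c(OCc2ccccc2)cc(OCc2ccccc2)cc1OCOC
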